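**Plan**
Cuts: first the two depside ester bonds, acyl–O4 of ring B (to ring C) and acyl–O4 of ring A (to ring B). The orsellinate ring is then cut at C1–C2, C2–C3, C4–C5 and C5–C6, leaving an open-chain α′-diazo enone (C2, C5, C6, C1 with the CH3 and ester carbons) and a siloxyethyne (C3, C4).
Enabling feature: ring A, counted from its carboxyl carbon C1, has CH3 on C6, H on C3 and C5, a free OH on C2 and an acylated oxygen on C4, and ring B repeats this pattern. A vinylketene–siloxyalkyne benzannulation gives this resorcinol with C2–OH free and C4–O silylated, so the two oxygens are differentiated as soon as the ring exists.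
Forward: Wittig olefination and diazo transfer give the diazo enone, and the benzannulation closes the only ring that is built. Its product is divided: desilylation gives the ring A phenol, hydrogenolysis gives the ring B acid.
Joining: the B acid goes onto O4 of A, O4 of B is desilylated, the ring C acid (three steps from methyl orsellinate by Elbs oxidation) goes onto O4 of B, and one hydrogenolysis finishes the route.
Stereochemistry: the target has no stereocentre. The only stereochemical element is the E alkene of the diazo enone, set by the stabilised ylide, so that the ester points away from the ketene terminus when the triene folds.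

Key step: step 4

Remark: positions in each ring are counted from the carbon bearing the carboxyl or acyl group (C1). The hydrogen-bonded C2 hydroxyls of rings A and B are carried unprotected.

**Step 1**
Reactants: 1 butane-2,3-dione; 2 benzyl (triphenylphosphoranylidene)acetate
Product: 3 benzyl (E)-3-methyl-4-oxopent-2-enoate
Conditions: 1 (3 equiv), CH2Cl2, 25 °C
Reagents that add atoms: none
Why: Wittig olefination with a stabilised ylide: the 1,2-diketone is electrophilic enough to react at 25 °C, its excess should hold the reaction at mono-olefination, and the reversible addition step should place the ester trans to the acetyl group (E alkene).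

**Step 2**
Reactants: 3 benzyl (E)-3-methyl-4-oxopent-2-enoate
Product: 6 benzyl (E)-5-diazo-3-methyl-4-oxopent-2-enoate, via lithium enolate 4 (not isolated), via trifluoroacetyl diketone 5 (not isolated)
Conditions: LiN(SiMe3)2, THF, −78 °C; CF3CO2CH2CF3, −78 °C; aq HCl; then 4-AcNHC6H4SO2N3, Et3N, H2O (1 equiv), MeCN, 25 °C
Reagents that add atoms: 4-acetamidobenzenesulfonyl azide, CC(=O)Nc1ccc(cc1)S(=O)(=O)N=[N+]=[N-] (N2 of 6); 2,2,2-trifluoroethyl trifluoroacetate, O=C(OCC(F)(F)F)C(F)(F)F (CF3CO of 5 only); LiN(SiMe3)2, [Li]N([Si](C)(C)C)[Si](C)(C)C (Li of 4 only)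
Why: Detrifluoroacetylative diazo transfer (a Regitz-type deacylative transfer): the acetyl CH3 is the only α-position of the ketone, its kinetic enolate 4 undergoes Claisen trifluoroacetylation, and the acidic diketone 5 takes up the diazo group under Et3N and sheds CF3CO, a sequence established for α′-diazo enones that never exposes the electron-poor alkene to diazomethane.

**Step 3**
Reactants: 7 acetylene
Product: 10 triisopropylsilyloxyethyne, via lithium acetylide 8 (not isolated), via lithium ethynolate 9 (not isolated)
Conditions: 7 (excess), n-BuLi, THF, −78 °C; t-BuOOLi [t-BuOOH + LiN(SiMe3)2, THF, −78 °C], −78 → −10 °C; i-Pr3SiOTf, −78 → 0 °C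
Reagents that add atoms: tert-butyl hydroperoxide, CC(C)(C)OO (the oxygen atom); triisopropylsilyl trifluoromethanesulfonate, CC(C)[Si](OS(=O)(=O)C(F)(F)F)(C(C)C)C(C)C (the silyl group); n-butyllithium, [Li]CCCC (Li of 8 and 9 only)
Why: Electrophilic oxygenation of a lithium acetylide with lithium tert-butyl peroxide, followed by O-silylation of the ynolate with a bulky, hard silyl triflate, is the standard synthesis of 1-siloxyalkynes, and excess acetylene with low temperature should hold back disproportionation of 8.

**Step 4**
Reactants: 6 benzyl (E)-5-diazo-3-methyl-4-oxopent-2-enoate; 10 triisopropylsilyloxyethyne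
Product: 15 benzyl 2-hydroxy-6-methyl-4-(triisopropylsilyloxy)benzoate, via vinylketene 11 (not isolated), via 4-alkenylcyclobutenone 12 (not isolated), via dienylketene 13 (not isolated), via cyclohexadienone 14 (not isolated)
Conditions: 10 (2 equiv), hν (254 nm, low-pressure Hg lamps, quartz), degassed ClCH2CH2Cl (0.1 M), 25 °C; then 80 °C
Reagents that add atoms: none
Why: Irradiation of 6 releases N2 with a 1,2-shift of the alkenyl group onto the former diazo carbon (photochemical Wolff rearrangement, forming C5–C6) and gives vinylketene 11, whose C=C bond adds to 10 in a (2+2) cycloaddition (C2–C3 and C4–C5) to give 4-alkenylcyclobutenone 12. A reversible 4π electrocyclic opening of 12, started by light and completed by the final heating, breaks the C2–C5 bond and gives dienylketene 13. Ring A closes as a six-membered carbocycle by thermal disrotatory 6π electrocyclisation of 13 (C1–C2) and dienone 14 enolises to the phenol; the sequence is the Danheiser benzannulation in its diazo ketone form, for which siloxyalkynes are established partners that give resorcinol monosilyl ethers. No stereocentre remains, because the sp3 carbons of 12 and 14 form as racemates and are erased by ring opening and enolisation. The selectivity required is regiochemical, the electrophilic ketene carbonyl carbon having to bond to the unsubstituted alkyne carbon, and oxygen donation in 10 secures it by making that CH carbon the nucleophilic one, so the silyl ether ends on C4 and the new hydroxyl on C2 next to the ester. The E alkene of 6 leaves only hydrogen on the inner side of C1 during closure, and since only the dienylketene with the alkenyl group turned inward can cyclise, the reversible opening of 12 should funnel the material to 15.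

**Step 5**
Reactants: 15 benzyl 2-hydroxy-6-methyl-4-(triisopropylsilyloxy)benzoate
Product: 16 benzyl 2,4-dihydroxy-6-methylbenzoate (ring A unit)
Conditions: n-Bu4NF, AcOH (1:1), THF, 0 °C
Reagents that add atoms: none
Why: Fluoride cleavage of an aryl silyl ether, buffered with acetic acid so that no free phenoxide attacks the benzyl ester, should unmask O4 as the only hydroxyl not hydrogen-bonded to a carbonyl group.

**Step 6**
Reactants: 15 benzyl 2-hydroxy-6-methyl-4-(triisopropylsilyloxy)benzoate
Product: 17 2-hydroxy-6-methyl-4-(triisopropylsilyloxy)benzoic acid (ring B unit)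
Conditions: H2 (1 atm), 10% Pd/C, EtOAc, 25 °C
Reagents that add atoms: none
Why: Catalytic hydrogenolysis of a benzyl ester leaves the aryl silyl ether and the arene untouched and should give the ring B acid with O4 still blocked, to be kept at or below 25 °C because orsellinic acids decarboxylate on heating.

**Step 7**
Reactants: 16 benzyl 2,4-dihydroxy-6-methylbenzoate; 17 2-hydroxy-6-methyl-4-(triisopropylsilyloxy)benzoic acid
Product: 19 benzyl 2-hydroxy-4-{[2-hydroxy-6-methyl-4-(triisopropylsilyloxy)benzoyl]oxy}-6-methylbenzoate, via mixed anhydride 18 (not isolated)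
Conditions: (CF3CO)2O, toluene, 0 → 25 °C; aq NaHCO3 wash
Reagents that add atoms: trifluoroacetic anhydride, O=C(OC(=O)C(F)(F)F)C(F)(F)F (CF3CO of 18 only)
Why: Depside esterification through a mixed aroyl trifluoroacetic anhydride: the electron-rich, doubly ortho-substituted acid is activated as 18 and should be transferred to O4 of 16, since both C2 hydroxyls are deactivated by chelation to their ortho carbonyl groups and O4 of ring B is silylated, so neither self-condensation nor O2 acylation is expected.

**Step 8**
Reactants: 19 benzyl 2-hydroxy-4-{[2-hydroxy-6-methyl-4-(triisopropylsilyloxy)benzoyl]oxy}-6-methylbenzoate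
Product: 20 benzyl 4-[(2,4-dihydroxy-6-methylbenzoyl)oxy]-2-hydroxy-6-methylbenzoate
Conditions: n-Bu4NF, AcOH (1:1), THF, 0 °C
Reagents that add atoms: none
Why: Buffered fluoride desilylation of an aryl silyl ether, in which acetic acid and the low temperature should keep the liberated phenol protonated so that the aryl ester link and the benzyl ester survive.

**Step 9**
Reactants: 21 methyl 2,4-dihydroxy-6-methylbenzoate (methyl orsellinate)
Product: 23 methyl 2,4,5-trihydroxy-6-methylbenzoate, via aryl potassium sulfate 22 (not isolated)
Conditions: K2S2O8, aq KOH, 0 → 25 °C; then aq HCl, 80 °C, under N2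
Reagents that add atoms: K2S2O8 (dipotassium peroxydisulfate), [K+].[K+].[O-]S(=O)(=O)OOS(=O)(=O)[O-] (OSO3K of 22, O5 of 23)
Why: Elbs persulfate oxidation: peroxydisulfate attacks the phenoxide para to O2, which is C5 (the position para to O4 is C1 and is blocked), the sulfate group of 22 shields the new oxygen from over-oxidation until acid hydrolysis, and 2,4-dihydroxybenzoyl compounds are known to give their 5-hydroxy derivatives this way.

**Step 10**
Reactants: 23 methyl 2,4,5-trihydroxy-6-methylbenzoate
Product: 24 methyl 2,4,5-tris(benzyloxy)-6-methylbenzoate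
Conditions: BnBr (3.5 equiv), K2CO3, DMF, 60 °C, under Ar
Reagents that add atoms: benzyl bromide, BrCc1ccccc1
Why: Williamson etherification of all three phenols, with warm DMF to bring the chelated O2 to reaction and an inert atmosphere to keep the hydroxyquinol from air oxidation.

**Step 11**
Reactants: 24 methyl 2,4,5-tris(benzyloxy)-6-methylbenzoate
Product: 25 2,4,5-tris(benzyloxy)-6-methylbenzoic acid (ring C unit)
Conditions: KOH, DMSO–H2O, 100 °C; then aq HCl, 0 °C
Reagents that add atoms: KOH (potassium hydroxide), [K+].[OH-]
Why: Saponification of a hindered 2,6-disubstituted benzoate needs poorly solvated hydroxide in hot aqueous DMSO, conditions that benzyl aryl ethers tolerate.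

**Step 12**
Reactants: 20 benzyl 4-[(2,4-dihydroxy-6-methylbenzoyl)oxy]-2-hydroxy-6-methylbenzoate; 25 2,4,5-tris(benzyloxy)-6-methylbenzoic acid
Product: 27 benzyl 2-hydroxy-4-[(2-hydroxy-6-methyl-4-{[2,4,5-tris(benzyloxy)-6-methylbenzoyl]oxy}benzoyl)oxy]-6-methylbenzoate, via mixed anhydride 26 (not isolated)
Conditions: (CF3CO)2O, toluene, 25 °C; aq NaHCO3 wash
Reagents that add atoms: trifluoroacetic anhydride, O=C(OC(=O)C(F)(F)F)C(F)(F)F (CF3CO of 26 only)
Why: Depside esterification by the mixed trifluoroacetic anhydride method, which suits crowded electron-rich acids and should deliver the aroyl group of 26 to O4 of ring B, the only hydroxyl of 20 not locked in a hydrogen bond to an ortho carbonyl group.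

**Step 13**
Reactants: 27 benzyl 2-hydroxy-4-[(2-hydroxy-6-methyl-4-{[2,4,5-tris(benzyloxy)-6-methylbenzoyl]oxy}benzoyl)oxy]-6-methylbenzoate
Product: 28 2-hydroxy-4-[(2-hydroxy-6-methyl-4-{[2,4,5-trihydroxy-6-methylbenzoyl]oxy}benzoyl)oxy]-6-methylbenzoic acid (CNP0248995.0)
Conditions: H2 (1 atm), 10% Pd/C, EtOAc, 25 °C
Reagents that add atoms: none
Why: Global catalytic hydrogenolysis cleaves the benzyl ester and the three benzyl aryl ethers under neutral conditions in a non-nucleophilic solvent, so the two depside links should be neither reduced nor transesterified.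

**Compound list**
1 | butane-2,3-dione | CC(=O)C(C)=O | starting material
2 | benzyl (triphenylphosphoranylidene)acetate | O=C(C=P(c1ccccc1)(c1ccccc1)c1ccccc1)OCc1ccccc1 | starting material
3 | benzyl (E)-3-methyl-4-oxopent-2-enoate | CC(=O)/C(C)=C/C(=O)OCc1ccccc1 | intermediate
4 | lithium (3E)-5-(benzyloxy)-3-methyl-5-oxopenta-1,3-dien-2-olate | [Li+].[O-]C(=C)/C(C)=C/C(=O)OCc1ccccc1 | intermediate (not isolated)
5 | benzyl (E)-7,7,7-trifluoro-3-methyl-4,6-dioxohept-2-enoate | O=C(CC(=O)C(F)(F)F)/C(C)=C/C(=O)OCc1ccccc1 | intermediate (not isolated)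
6 | benzyl (E)-5-diazo-3-methyl-4-oxopent-2-enoate | [N-]=[N+]=CC(=O)/C(C)=C/C(=O)OCc1ccccc1 | intermediate
7 | acetylene | C#C | starting material
8 | lithium acetylide | [Li+].[C-]#C | intermediate (not isolated)
9 | lithium ethynolate | [Li+].[O-]C#C | intermediate (not isolated)
10 | triisopropylsilyloxyethyne | C#CO[Si](C(C)C)(C(C)C)C(C)C | intermediate
11 | benzyl (E)-3-methyl-5-oxopenta-2,4-dienoate (vinylketene) | O=C=C/C(C)=C/C(=O)OCc1ccccc1 | intermediate (not isolated)
12 | benzyl (E)-3-[4-oxo-2-(triisopropylsilyloxy)cyclobut-2-en-1-yl]but-2-enoate (racemic) | O=C1C=C(O[Si](C(C)C)(C(C)C)C(C)C)C1/C(C)=C/C(=O)OCc1ccccc1 | intermediate (not isolated)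
13 | benzyl (2E,4E)-3-methyl-7-oxo-5-(triisopropylsilyloxy)hepta-2,4,6-trienoate (dienylketene) | O=C=C/C(O[Si](C(C)C)(C(C)C)C(C)C)=C\C(C)=C\C(=O)OCc1ccccc1 | intermediate (not isolated)
14 | benzyl 2-methyl-6-oxo-4-(triisopropylsilyloxy)cyclohexa-2,4-diene-1-carboxylate (racemic) | O=C1C=C(O[Si](C(C)C)(C(C)C)C(C)C)C=C(C)C1C(=O)OCc1ccccc1 | intermediate (not isolated)
15 | benzyl 2-hydroxy-6-methyl-4-(triisopropylsilyloxy)benzoate | Cc1cc(O[Si](C(C)C)(C(C)C)C(C)C)cc(O)c1C(=O)OCc1ccccc1 | intermediate
16 | benzyl 2,4-dihydroxy-6-methylbenzoate | Cc1cc(O)cc(O)c1C(=O)OCc1ccccc1 | intermediate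
17 | 2-hydroxy-6-methyl-4-(triisopropylsilyloxy)benzoic acid | Cc1cc(O[Si](C(C)C)(C(C)C)C(C)C)cc(O)c1C(=O)O | intermediate
18 | 2-hydroxy-6-methyl-4-(triisopropylsilyloxy)benzoic trifluoroacetic anhydride | Cc1cc(O[Si](C(C)C)(C(C)C)C(C)C)cc(O)c1C(=O)OC(=O)C(F)(F)F | intermediate (not isolated)
19 | benzyl 2-hydroxy-4-{[2-hydroxy-6-methyl-4-(triisopropylsilyloxy)benzoyl]oxy}-6-methylbenzoate | Cc1cc(OC(=O)c2c(C)cc(O[Si](C(C)C)(C(C)C)C(C)C)cc2O)cc(O)c1C(=O)OCc1ccccc1 | intermediate
20 | benzyl 4-[(2,4-dihydroxy-6-methylbenzoyl)oxy]-2-hydroxy-6-methylbenzoate | Cc1cc(OC(=O)c2c(C)cc(O)cc2O)cc(O)c1C(=O)OCc1ccccc1 | intermediate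
21 | methyl 2,4-dihydroxy-6-methylbenzoate | COC(=O)c1c(O)cc(O)cc1C | starting material
22 | potassium 2,4-dihydroxy-5-(methoxycarbonyl)-6-methylphenyl sulfate | COC(=O)c1c(O)cc(O)c(OS(=O)(=O)[O-])c1C.[K+] | intermediate (not isolated)
23 | methyl 2,4,5-trihydroxy-6-methylbenzoate | COC(=O)c1c(O)cc(O)c(O)c1C | intermediate
24 | methyl 2,4,5-tris(benzyloxy)-6-methylbenzoate | COC(=O)c1c(OCc2ccccc2)cc(OCc2ccccc2)c(OCc2ccccc2)c1C | intermediate
25 | 2,4,5-tris(benzyloxy)-6-methylbenzoic acid | Cc1c(OCc2ccccc2)c(OCc2ccccc2)cc(OCc2ccccc2)c1C(=O)O | intermediate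
26 | 2,4,5-tris(benzyloxy)-6-methylbenzoic trifluoroacetic anhydride | Cc1c(OCc2ccccc2)c(OCc2ccccc2)cc(OCc2ccccc2)c1C(=O)OC(=O)C(F)(F)F | intermediate (not isolated)
27 | benzyl 2-hydroxy-4-[(2-hydroxy-6-methyl-4-{[2,4,5-tris(benzyloxy)-6-methylbenzoyl]oxy}benzoyl)oxy]-6-methylbenzoate | Cc1cc(OC(=O)c2c(C)cc(OC(=O)c3c(OCc4ccccc4)cc(OCc4ccccc4)c(OCc4ccccc4)c3C)cc2O)cc(O)c1C(=O)OCc1ccccc1 | intermediate
28 | 2-hydroxy-4-[(2-hydroxy-6-methyl-4-{[2,4,5-trihydroxy-6-methylbenzoyl]oxy}benzoyl)oxy]-6-methylbenzoic acid (CNP0248995.0) | Cc1cc(OC(=O)c2c(C)cc(OC(=O)c3c(O)cc(O)c(O)c3C)cc2O)cc(O)c1C(=O)O | target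

**Step count**
Total: 13 steps. Longest linear sequence: 8 steps (1, 2, 4, 5 or 6, 7, 8, 12, 13).

**Steps most likely to fail**

Step 4.
- Light may isomerise the enoate from E to Z. That turns the ester inward and opens an oxa-6π escape route for the ketene.
- The diazo group of one molecule may add as a dipole to the electron-poor alkene of another.
- Opening of the cyclobutenone may stall.
- Fallback: take the same arene from the aromatic pool, setting out from methyl orsellinate 21. Saponification with aqueous KOH and acidification in the cold would give orsellinic acid F1. Alkylation of its carboxylate with BnBr and KHCO3 in DMF would reach 16. Silylation of the non-chelated O4 of 16 with i-Pr3SiCl and imidazole would reach 15, so the route is rejoined at both branch compounds.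

Step 2.
- The amide base may remove a proton from the C3 methyl group, which is vinylogous to the ester and cis to it, instead of from the acetyl group.
- The base may add to the ene-dicarbonyl system.
- The product may degrade during the amine-mediated transfer.
- Fallback: a route without a strong base and without diazo transfer, setting out from 3. Soft enolisation with Me3SiOTf and Et3N touches only the ketone and would give benzyl (E)-3-methyl-4-(trimethylsilyloxy)penta-2,4-dienoate F2. N-Bromosuccinimide would convert it into benzyl (E)-5-bromo-3-methyl-4-oxopent-2-enoate F3. Substitution with N,N′-ditosylhydrazine and double sulfinate elimination with DBU in THF at 0 °C would return to 6.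

Step 3.
- Monolithium acetylide may disproportionate on warming before oxygen transfer.
- The unhindered ynolate may be silylated on carbon.
- The volatile product may be lost on isolation.
- Fallback: bring in the oxygen by cycloaddition instead of by peroxide, setting out from acetylene 7. Benzonitrile oxide (from N-hydroxybenzimidoyl chloride and Et3N) would add to give 3-phenylisoxazole F4. n-BuLi in THF at −78 °C would give 5-lithio-3-phenylisoxazole F5, which should fragment on warming into benzonitrile and lithium ethynolate 9. This is then silylated as in step 3 to give 10.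

**Further compounds**
F1 | step 4 | orsellinic acid (2,4-dihydroxy-6-methylbenzoic acid) | Cc1cc(O)cc(O)c1C(=O)O
F2 | step 2 | benzyl (E)-3-methyl-4-(trimethylsilyloxy)penta-2,4-dienoate | C=C(O[Si](C)(C)C)/C(C)=C/C(=O)OCc1ccccc1
F3 | step 2 | benzyl (E)-5-bromo-3-methyl-4-oxopent-2-enoate | O=C(CBr)/C(C)=C/C(=O)OCc1ccccc1
F4 | step 3 | 3-phenylisoxazole | c1ccc(cc1)-c1ccon1
F5 | step 3 | 5-lithio-3-phenylisoxazole | [Li]c1cc(-c2ccccc2)no1
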